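## Retrosynthetic overview

1. Numbering: C1 and C6 are the ring-fusion CH carbons (C1 next to the CMe2 carbon C11, C6 next to the carbinol carbon C7). C2=C3 is the ring alkene with the methyl on C3, C4 carries the ester oxygen, C5 is the ring CH2, and C8, C9, C10 are the CH2 groups between C7 and C11. Ring A is the cyclohexene, ring B the seven-membered ring.
2. Last disconnections: the C4–O ester bond (Mitsunobu coupling with O-silylated isovanillic acid, inverting C4); the C4 oxygen and C2=C3 alkene go back through a C4 enone to a plain C3=C4 alkene; the C7 methyl carbinol goes back to a C7 ketone.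
3. Feature carrying the strategy: with C7 as a carbonyl, the atoms C7, C6, C1, C11 and C10 make up a cyclopentanone cis-fused to ring A, and the remaining ring B atoms C8 and C9 are a vinyl group on C10. Ring B is disconnected at C7–C8 and reconnected as C7–C10; forward, a photochemical 1,3-acyl shift inserts C8–C9 into the five-membered ring.
4. The 2-vinyl hydrindanone comes from the parent hydrindanone by enolate addition to phenyl vinyl sulfoxide and sulfoxide pyrolysis. The hydrindanone comes from an enantioselective Diels–Alder reaction of 4,4-dimethylcyclopent-2-en-1-one with isoprene, which sets C1 and C6.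
5. Order of ring formation: five-membered ring (purchased), ring A (Diels–Alder), ring B (photochemical enlargement of the five-membered ring).

Key step: step 4

Assumption: the facial sense of the oxazaborolidinium catalyst in step 1 is taken from its α-C–H···O binding mode with acrylates and 2-cycloalkenones and is not secured for this substrate; the (R)-prolinol-derived catalyst is written, and the antipodal catalyst from (S)-prolinol would be used instead if the sense proves to be the reverse.

## Route

Step 1
Reactants: 1 4,4-dimethylcyclopent-2-en-1-one; 2 isoprene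
Product: 3 (3aS,7aR)-3,3,5-trimethyl-2,3,3a,4,7,7a-hexahydro-1H-inden-1-one (cis-fused hydrindanone, C7 ketone, C3=C4 alkene)
Conditions: (3aR)-1-(2-methylphenyl)-3,3-diphenyltetrahydro-1H,3H-pyrrolo[1,2-c][1,3,2]oxazaborole (20 mol%), HNTf2 (20 mol%), 2 (5 equiv), CH2Cl2, −20 → 0 °C, sealed vessel
Reagents that add atoms: none
Why: Diels–Alder reaction catalysed by the chiral oxazaborolidinium Lewis acid: the boron binds the enone carbonyl, one phenyl group of the catalyst covers one face of the enone double bond (future C6–C1) and isoprene adds suprafacially to the other, which sets C1 and C6 together as the cis ring fusion, while the larger HOMO coefficient at the CH2 next to the methyl-bearing carbon of isoprene bonds to the β-carbon C1 and so places the methyl on C3, 1,4 to the acyl-bearing C6.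

Step 2
Reactants: 3 (3aS,7aR)-3,3,5-trimethyl-2,3,3a,4,7,7a-hexahydro-1H-inden-1-one; 4 phenyl vinyl sulfoxide (racemic)
Product: 6 (2R,3aS,7aR)-3,3,5-trimethyl-2-[2-(phenylsulfinyl)ethyl]-2,3,3a,4,7,7a-hexahydro-1H-inden-1-one, via lithium enolate 5 (not isolated)
Conditions: LiN(i-Pr)2 (LDA), THF, −78 °C; then 4, −78 → −30 °C; AcOH quench
Reagents that add atoms: lithium diisopropylamide, CC(C)N([Li])C(C)C (its lithium is held in 5 only)
Why: Kinetic enolisation with the hindered amide base should remove a proton from the CH2 group C10 in preference to the ring-fusion methine C6, and the enolate then adds in a Michael reaction to the vinyl sulfoxide (a vinyl cation equivalent) from the convex face of the cis-fused bicycle, so the side chain on C10 is expected cis to H1 and H6; this centre is erased in step 4, so its epimer is carried along without harm.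

Step 3
Reactants: 6 (2R,3aS,7aR)-3,3,5-trimethyl-2-[2-(phenylsulfinyl)ethyl]-2,3,3a,4,7,7a-hexahydro-1H-inden-1-one
Product: 7 (2R,3aS,7aR)-2-ethenyl-3,3,5-trimethyl-2,3,3a,4,7,7a-hexahydro-1H-inden-1-one (vinyl group C9=C8 on C10)
Conditions: toluene, CaCO3 (suspended), 110 °C
Reagents that add atoms: none
Why: Thermal syn-elimination of the sulfoxide (sulfoxide pyrolysis): the only β-hydrogens are on the CH2 attached to C10, so the terminal vinyl group must form, and the neutral buffered medium should keep the β,γ-double bond out of conjugation with the ketone.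

Step 4
Reactants: 7 (2R,3aS,7aR)-2-ethenyl-3,3,5-trimethyl-2,3,3a,4,7,7a-hexahydro-1H-inden-1-one
Product: 8 (4aR,9aS)-2,9,9-trimethyl-1,4,4a,6,9,9a-hexahydro-5H-benzo[7]annulen-5-one (cis-fused; C7 ketone, Z C9=C10 alkene in ring B, C3=C4 alkene in ring A)
Conditions: hν (300 nm lamps, Pyrex), degassed cyclohexane (0.01 M), rt, stopped at the photostationary state, recovered 7 recycled
Reagents that add atoms: none
Why: Direct n→π* excitation of the β,γ-unsaturated ketone gives the singlet state, which cleaves the allylic C7–C10 bond (Norrish type 1) to an acyl radical at C7 and an allyl radical over C10–C9–C8 that stay tethered through C6, C1 and C11, and the pair recombines at the terminus C8, forming C7–C8 and leaving the alkene at C9=C10. This is the photochemical 1,3-acyl shift of β,γ-unsaturated ketones, known as a two-carbon ring expansion of 2-vinylcycloalkanones. Ring B is closed by this C7–C8 recombination, that is by enlargement of the five-membered ring (C7, C6, C1, C11, C10) to the seven-membered ring and not by cyclisation of an open chain, and the ring size allows only the cis C9=C10 alkene. No stereocentre is formed: C10 becomes sp2, so both C10 epimers of 7 converge, and C1 and C6 are not part of the bond that breaks. The step needs the singlet 1,3-shift to win over the triplet oxa-di-π-methane rearrangement, decarbonylation and the reverse shift of 8; unsensitised irradiation near 300 nm in a degassed hydrocarbon, the quaternary C11 (no hydrogen next to the allyl radical for disproportionation to an aldehyde) and the exchange of a vinyl group for a disubstituted ring alkene should favour 8, and the photolysis is interrupted at the photostationary state.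

Step 5
Reactants: 8 (4aR,9aS)-2,9,9-trimethyl-1,4,4a,6,9,9a-hexahydro-5H-benzo[7]annulen-5-one
Product: 9 (4aR,9aS)-2,9,9-trimethyl-1,4,4a,6,7,8,9,9a-octahydro-5H-benzo[7]annulen-5-one
Conditions: H2 (1 atm), RhCl(PPh3)3 (5 mol%), benzene, rt
Reagents that add atoms: none
Why: Homogeneous hydrogenation with RhCl(PPh3)3 reduces the cis-disubstituted C9=C10 alkene far faster than the trisubstituted C3=C4 alkene, and the neutral medium should leave the enolisable ring-fusion centre C6 cis.

Step 6
Reactants: 9 (4aR,9aS)-2,9,9-trimethyl-1,4,4a,6,7,8,9,9a-octahydro-5H-benzo[7]annulen-5-one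
Product: 10 (4aR,5S,9aS)-2,5,9,9-tetramethyl-4,4a,5,6,7,8,9,9a-octahydro-1H-benzo[7]annulen-5-ol
Conditions: MeMgBr, CeCl3 (anhydrous), THF, −78 °C; aq. NH4Cl
Reagents that add atoms: methylmagnesium bromide, C[Mg]Br
Why: 1,2-Addition of the organocerium reagent MeCeCl2, a nucleophile of low basicity that should not epimerise C6; it is expected to attack C7 from the convex face of the cis-fused bicycle, anti to the C6–C5 bond, which places the methyl cis to H6 and the hydroxyl trans to it (S at C7).

Step 7
Reactants: 10 (4aR,5S,9aS)-2,5,9,9-tetramethyl-4,4a,5,6,7,8,9,9a-octahydro-1H-benzo[7]annulen-5-ol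
Product: 12 (4aR,5S,9aS)-5-hydroxy-2,5,9,9-tetramethyl-4,4a,5,6,7,8,9,9a-octahydro-3H-benzo[7]annulen-3-one oxime, via nitrosochloride 11 (not isolated)
Conditions: i-AmONO, conc. HCl, EtOH, −15 °C; then crude adduct in pyridine, 70 °C
Reagents that add atoms: isoamyl nitrite, CC(C)CCON=O; hydrogen chloride, Cl (its chlorine is held in 11 only)
Why: Markovnikov electrophilic addition of nitrosyl chloride (nitroso group on the less substituted C4, chloride on the tertiary C3), then tautomerisation to the α-chloro oxime and base-promoted loss of HCl to the conjugated oxime with the endocyclic C2=C3 alkene, the classical sequence that turns 1-methylcyclohexenes such as limonene and α-terpineol into their 2-methylcyclohex-2-enone oximes.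

Step 8
Reactants: 12 (4aR,5S,9aS)-5-hydroxy-2,5,9,9-tetramethyl-4,4a,5,6,7,8,9,9a-octahydro-3H-benzo[7]annulen-3-one oxime
Product: 13 (4aR,5S,9aS)-5-hydroxy-2,5,9,9-tetramethyl-4,4a,5,6,7,8,9,9a-octahydro-3H-benzo[7]annulen-3-one (C4 enone, C2=C3)
Conditions: TiCl3 (aq.), NH4OAc, THF–H2O, rt
Reagents that add atoms: water, O
Why: Reductive deoximation: trivalent titanium cleaves the N–O bond and the resulting imine is hydrolysed in the buffered aqueous medium, which should be mild enough for the tertiary alcohol and the enone.

Step 9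
Reactants: 13 (4aR,5S,9aS)-5-hydroxy-2,5,9,9-tetramethyl-4,4a,5,6,7,8,9,9a-octahydro-3H-benzo[7]annulen-3-one
Product: 14 (3S,4aR,5S,9aS)-2,5,9,9-tetramethyl-4,4a,5,6,7,8,9,9a-octahydro-3H-benzo[7]annulene-3,5-diol (C4 hydroxyl cis to the C6–C7 bond; the C4 epimer of the alcohol in the target)
Conditions: NaBH4, CeCl3·7H2O, MeOH, −40 °C
Reagents that add atoms: none
Why: Luche 1,2-reduction of the enone; hydride should reach C4 from the convex face, away from the C6–C7 bond (the course that takes carvone to cis-carveol), so the C4 hydroxyl ends cis to C7 (S at C4), which is the epimer required for the inversion in step 11.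

Step 10
Reactants: 15 isovanillic acid (3-hydroxy-4-methoxybenzoic acid)
Product: 17 3-[(tert-butyldimethylsilyl)oxy]-4-methoxybenzoic acid, via bis-silyl derivative 16 (not isolated)
Conditions: TBSCl (2.3 equiv), imidazole, DMF, rt; then AcOH–THF–H2O, rt
Reagents that add atoms: tert-butyldimethylsilyl chloride, CC(C)(C)[Si](C)(C)Cl
Why: Silylation of both the phenol and the acid, then selective hydrolysis of the far more labile silyl ester in aqueous acetic acid, should leave the aryl silyl ether and free the carboxylic acid.

Step 11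
Reactants: 14 (3S,4aR,5S,9aS)-2,5,9,9-tetramethyl-4,4a,5,6,7,8,9,9a-octahydro-3H-benzo[7]annulene-3,5-diol; 17 3-[(tert-butyldimethylsilyl)oxy]-4-methoxybenzoic acid
Product: 18 (3R,4aR,5S,9aS)-5-hydroxy-2,5,9,9-tetramethyl-4,4a,5,6,7,8,9,9a-octahydro-3H-benzo[7]annulen-3-yl 3-[(tert-butyldimethylsilyl)oxy]-4-methoxybenzoate
Conditions: PPh3, DIAD, THF, 0 °C → rt
Reagents that add atoms: none
Why: Mitsunobu esterification: the secondary allylic alcohol is activated as its alkoxyphosphonium ion and displaced by the carboxylate from the open convex face in an SN2 reaction with inversion, which sets C4 as R (oxygen cis to H1 and H6), while the tertiary C7 alcohol is not activated and the phenol is masked.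

Step 12
Reactants: 18 (3R,4aR,5S,9aS)-5-hydroxy-2,5,9,9-tetramethyl-4,4a,5,6,7,8,9,9a-octahydro-3H-benzo[7]annulen-3-yl 3-[(tert-butyldimethylsilyl)oxy]-4-methoxybenzoate
Product: 19 (3R,4aR,5S,9aS)-5-hydroxy-2,5,9,9-tetramethyl-4,4a,5,6,7,8,9,9a-octahydro-3H-benzo[7]annulen-3-yl 3-hydroxy-4-methoxybenzoate (CNP0210711.3)
Conditions: Bu4NF, AcOH, THF, 0 °C
Reagents that add atoms: none
Why: Fluoride cleavage of the aryl silyl ether, buffered with acetic acid so that the liberated phenoxide should not attack the benzoate ester.

## Compound list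

1 | 4,4-dimethylcyclopent-2-en-1-one | CC1(C)CC(=O)C=C1 | starting material
2 | isoprene (2-methylbuta-1,3-diene) | CC(=C)C=C | starting material
3 | (3aS,7aR)-3,3,5-trimethyl-2,3,3a,4,7,7a-hexahydro-1H-inden-1-one | CC1=CC[C@@H]2[C@H](C1)C(C)(C)CC2=O | intermediate
4 | phenyl vinyl sulfoxide (racemic) | C=CS(=O)c1ccccc1 | starting material
5 | lithium enolate of 3 (C7–O–Li, C7=C10) | CC1=CC[C@@H]2[C@H](C1)C(C)(C)C=C2O[Li] | intermediate (not isolated)
6 | (2R,3aS,7aR)-3,3,5-trimethyl-2-[2-(phenylsulfinyl)ethyl]-2,3,3a,4,7,7a-hexahydro-1H-inden-1-one (both sulfur epimers) | CC1=CC[C@@H]2[C@H](C1)C(C)(C)[C@@H](CCS(=O)c1ccccc1)C2=O | intermediate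
7 | (2R,3aS,7aR)-2-ethenyl-3,3,5-trimethyl-2,3,3a,4,7,7a-hexahydro-1H-inden-1-one | CC1=CC[C@@H]2[C@H](C1)C(C)(C)[C@@H](C=C)C2=O | intermediate (precursor of the key step)
8 | (4aR,9aS)-2,9,9-trimethyl-1,4,4a,6,9,9a-hexahydro-5H-benzo[7]annulen-5-one | CC1=CC[C@@H]2[C@H](C1)C(C)(C)/C=C\CC2=O | intermediate (product of the key step)
9 | (4aR,9aS)-2,9,9-trimethyl-1,4,4a,6,7,8,9,9a-octahydro-5H-benzo[7]annulen-5-one | CC1=CC[C@@H]2[C@H](C1)C(C)(C)CCCC2=O | intermediate
10 | (4aR,5S,9aS)-2,5,9,9-tetramethyl-4,4a,5,6,7,8,9,9a-octahydro-1H-benzo[7]annulen-5-ol | CC1=CC[C@@H]2[C@H](C1)C(C)(C)CCC[C@]2(C)O | intermediate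
11 | nitrosyl chloride adduct of 10 (chlorine on C3, nitroso on C4, trans; drawn as the monomer) | C[C@]1(Cl)[C@H](N=O)C[C@@H]2[C@H](C1)C(C)(C)CCC[C@]2(C)O | intermediate (not isolated)
12 | (4aR,5S,9aS)-5-hydroxy-2,5,9,9-tetramethyl-4,4a,5,6,7,8,9,9a-octahydro-3H-benzo[7]annulen-3-one oxime (oxime geometry not fixed) | ON=C1C[C@@H]2[C@H](C=C1C)C(C)(C)CCC[C@]2(C)O | intermediate
13 | (4aR,5S,9aS)-5-hydroxy-2,5,9,9-tetramethyl-4,4a,5,6,7,8,9,9a-octahydro-3H-benzo[7]annulen-3-one | O=C1C[C@@H]2[C@H](C=C1C)C(C)(C)CCC[C@]2(C)O | intermediate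
14 | (3S,4aR,5S,9aS)-2,5,9,9-tetramethyl-4,4a,5,6,7,8,9,9a-octahydro-3H-benzo[7]annulene-3,5-diol | O[C@H]1C[C@@H]2[C@H](C=C1C)C(C)(C)CCC[C@]2(C)O | intermediate
15 | isovanillic acid (3-hydroxy-4-methoxybenzoic acid) | COc1ccc(C(=O)O)cc1O | starting material
16 | tert-butyldimethylsilyl 3-[(tert-butyldimethylsilyl)oxy]-4-methoxybenzoate | COc1ccc(C(=O)O[Si](C)(C)C(C)(C)C)cc1O[Si](C)(C)C(C)(C)C | intermediate (not isolated)
17 | 3-[(tert-butyldimethylsilyl)oxy]-4-methoxybenzoic acid | COc1ccc(C(=O)O)cc1O[Si](C)(C)C(C)(C)C | intermediate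
18 | (3R,4aR,5S,9aS)-5-hydroxy-2,5,9,9-tetramethyl-4,4a,5,6,7,8,9,9a-octahydro-3H-benzo[7]annulen-3-yl 3-[(tert-butyldimethylsilyl)oxy]-4-methoxybenzoate | COc1ccc(C(=O)O[C@@H]2C[C@@H]3[C@H](C=C2C)C(C)(C)CCC[C@]3(C)O)cc1O[Si](C)(C)C(C)(C)C | intermediate
19 | (3R,4aR,5S,9aS)-5-hydroxy-2,5,9,9-tetramethyl-4,4a,5,6,7,8,9,9a-octahydro-3H-benzo[7]annulen-3-yl 3-hydroxy-4-methoxybenzoate | COc1ccc(C(=O)O[C@@H]2C[C@@H]3[C@H](C=C2C)C(C)(C)CCC[C@]3(C)O)cc1O | target

## Step count and risks

Total step count: 12. Longest linear sequence: 11 steps (steps 1 to 9, 11 and 12); step 10 is a one-step side branch.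

The three steps most likely to fail:

**Step 4 (photochemical 1,3-acyl shift).** The photolysis may settle at an unfavourable photostationary ratio, or leak into triplet oxa-di-π-methane rearrangement, ketene formation by hydrogen transfer within the radical pair, and decarbonylation. Fallback, setting out from 3 and returning at 9: ring B is made without the vinyl group by two one-carbon ring enlargements. Treatment of 3 with TMSCHN2 and BF3·OEt2 in CH2Cl2 at −78 °C (diazoalkane ring expansion, the less substituted α-carbon C10 migrating), followed by acidic protodesilylation, should give the cis-fused six-membered ketone (4aS,8aR)-4,4,6-trimethyl-3,4,4a,5,8,8a-hexahydronaphthalen-1(2H)-one F1. A second round on F1, where the new unhindered CH2 migrates, should give cycloheptanone 9, and the route resumes at step 6.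

**Step 2 (enolate addition to the vinyl sulfoxide).** Deprotonation at the ring-fusion carbon C6 may compete with that at the neopentyl CH2 C10, and proton transfer between enolate and adduct may lead to regioisomers and double addition. Fallback, setting out from 1 and returning at 7: the two-carbon unit is attached before the cycloaddition, where only one enolisable position exists. Enone 1 with LiN(i-Pr)2 and 4 should give 4,4-dimethyl-5-[2-(phenylsulfinyl)ethyl]cyclopent-2-en-1-one F2. Pyrolysis in toluene should give racemic 5-ethenyl-4,4-dimethylcyclopent-2-en-1-one F3. The Diels–Alder reaction of F3 with 2 under the catalyst of step 1, relying on catalyst control of the face, should give 7 as a mixture of C10 epimers, both of which serve in step 4.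

**Step 7 (nitrosyl chloride addition and dehydrochlorination).** Under the acidic nitrosating conditions the tertiary C7 alcohol may ionise or add across ring A to the developing C3 cation (a cineole-type ether), and the nitroso dimer may resist clean loss of HCl. Fallback, setting out from 10 and returning at 13: the enone is reached through the saturated C4 ketone.
- Hydroboration–oxidation of 10 (BH3·THF; NaOH, H2O2) from the convex face should give (2R,3R,4aR,5S,9aS)-2,5,9,9-tetramethyldecahydro-1H-benzo[7]annulene-3,5-diol F4.
- Dess–Martin oxidation of the secondary alcohol should give the hydroxy ketone (4aR,5S,9aS)-5-hydroxy-2,5,9,9-tetramethyldecahydro-3H-benzo[7]annulen-3-one F5.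
- TMSCl, NaI and Et3N in MeCN should give the more substituted C3=C4 trimethylsilyl enol ether, silylated also on the C7 oxygen, F6.
- Saegusa–Ito oxidation with Pd(OAc)2 in MeCN should give the C7 trimethylsilyl ether of the enone, F7, and dilute aqueous acid frees 13.

## Further compounds

F1 | step 4 | (4aS,8aR)-4,4,6-trimethyl-3,4,4a,5,8,8a-hexahydronaphthalen-1(2H)-one | CC1=CC[C@@H]2[C@H](C1)C(C)(C)CCC2=O
F2 | step 2 | 4,4-dimethyl-5-[2-(phenylsulfinyl)ethyl]cyclopent-2-en-1-one (racemic) | CC1(C)C=CC(=O)C1CCS(=O)c1ccccc1
F3 | step 2 | 5-ethenyl-4,4-dimethylcyclopent-2-en-1-one (racemic) | CC1(C)C=CC(=O)C1C=C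
F4 | step 7 | (2R,3R,4aR,5S,9aS)-2,5,9,9-tetramethyldecahydro-1H-benzo[7]annulene-3,5-diol | C[C@H]1[C@H](O)C[C@@H]2[C@H](C1)C(C)(C)CCC[C@]2(C)O
F5 | step 7 | (4aR,5S,9aS)-5-hydroxy-2,5,9,9-tetramethyldecahydro-3H-benzo[7]annulen-3-one (C3 methyl epimerisable) | C[C@H]1C(=O)C[C@@H]2[C@H](C1)C(C)(C)CCC[C@]2(C)O
F6 | step 7 | C3=C4 trimethylsilyl enol ether of F5 with the C7 oxygen silylated | CC1=C(O[Si](C)(C)C)C[C@@H]2[C@H](C1)C(C)(C)CCC[C@]2(C)O[Si](C)(C)C
F7 | step 7 | C7 trimethylsilyl ether of enone 13 | O=C1C[C@@H]2[C@H](C=C1C)C(C)(C)CCC[C@]2(C)O[Si](C)(C)C
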